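**Retrosynthetic overview**

1. Target 18 comes from 17 by one global hydrogenolysis, which removes one benzyl ether and the diphenylmethylene ketal on O7/O8.
2. Key disconnection at the diarylmethine C1: both aryl–C1 bonds are cut (C1–C1′ to the pendant ring, C1–C8a to ring A). Enabling feature: C1 is the one carbon bonded to both arenes, each through a carbon para to an oxygen (C1′ para to O4′, C8a para to the C6 methoxy O). C1 also stands 1,4 to O9′ along C1–C2–C3–C9′–O9′. A 2-methoxytetrahydrofuran made of C1, C2, C3, C9′ and O9′ is therefore a masked 1,1-dielectrophile, which leads back to acetal 12 and aryltrifluoroborate 14.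
3. 12 comes from trans-lactone 10 by moving the oxygen ring from C9 to C1. 10 comes from (R)-β-arylmethyl-γ-butyrolactone 7 and trimethyl orthoformate 8, with C2 set anti to C3.
4. 7 comes from Stobbe half-ester 4 by asymmetric hydrogenation (C3). 4 comes from aldehyde 2 and dimethyl succinate 3, and 2 comes from 5-hydroxyvanillin 1.
5. Ring order: dioxole ketal (temporary), then butyrolactone (temporary), then tetrahydrofuran (temporary). Ring B comes last, in the key step, at the expense of the tetrahydrofuran.

Key step: step 8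

Remark: locants follow the aryltetralin skeleton (C1 aryl-bearing, C2, C3, C4, C4a, C5–C8, C8a; C9/O9 = CH2O on C2; C9′/O9′ = CH2O on C3; primed = pendant ring). Salt 14 is assumed not to be on the market and is made from the commercial boronic acid 13.

Step 1
Reactants: 1 3,4-dihydroxy-5-methoxybenzaldehyde (5-hydroxyvanillin)
Product: 2 7-methoxy-2,2-diphenyl-1,3-benzodioxole-5-carbaldehyde
Conditions: Ph2CCl2 (1.2 equiv), Ph2O, 175 °C
Reagents that add atoms: dichlorodiphenylmethane, ClC(Cl)(c1ccccc1)c1ccccc1
Why: Ketalisation of a catechol with a gem-dichloride (double O-alkylation, HCl leaves as gas) masks both phenols at once in a five-membered ring that falls to hydrogenolysis at the end and ties O8 back from the neighbouring ring carbon.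

Step 2
Reactants: 2 7-methoxy-2,2-diphenyl-1,3-benzodioxole-5-carbaldehyde; 3 dimethyl succinate
Product: 4 (E)-3-(methoxycarbonyl)-4-(7-methoxy-2,2-diphenyl-1,3-benzodioxol-5-yl)but-3-enoic acid
Conditions: NaOMe, MeOH, reflux; then aq. HCl
Reagents that add atoms: none
Why: Stobbe condensation, in which the succinate enolate adds to the non-enolisable aldehyde, the aldolate lactonises, and base-induced E1cB opening gives the (E)-alkylidene half-ester with acid and ester already differentiated.

Step 3
Reactants: 4 (E)-3-(methoxycarbonyl)-4-(7-methoxy-2,2-diphenyl-1,3-benzodioxol-5-yl)but-3-enoic acid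
Product: 5 (3R)-3-(methoxycarbonyl)-4-(7-methoxy-2,2-diphenyl-1,3-benzodioxol-5-yl)butanoic acid
Conditions: H2 (5 bar), [Rh(cod)(Et-DuPhos)]OTf (0.5 mol %, ligand antipode that delivers the R acid), MeOH, rt
Reagents that add atoms: none
Why: Rh-catalysed asymmetric hydrogenation of an itaconate-type half-ester, whose carboxyl group and alkene chelate the cationic Rh–bisphospholane, sets C3 (R) by catalyst control, and the homogeneous catalyst leaves the ketal untouched.

Step 4
Reactants: 5 (3R)-3-(methoxycarbonyl)-4-(7-methoxy-2,2-diphenyl-1,3-benzodioxol-5-yl)butanoic acid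
Product: 7 (4R)-4-[(7-methoxy-2,2-diphenyl-1,3-benzodioxol-5-yl)methyl]dihydrofuran-2(3H)-one, via hydroxy acid 6 (not isolated)
Conditions: LiBH4 (2.5 equiv), THF, 0 °C → rt; then 1 M HCl, 0 °C → rt
Reagents that add atoms: none
Why: Chemoselective borohydride reduction, in which the acid is parked as its lithium carboxylate, only the methyl ester is reduced, and the γ-hydroxy acid 6 lactonises on acidification without touching C3.

Step 5
Reactants: 7 (4R)-4-[(7-methoxy-2,2-diphenyl-1,3-benzodioxol-5-yl)methyl]dihydrofuran-2(3H)-one; 8 trimethyl orthoformate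
Product: 10 (3S,4R)-3-(dimethoxymethyl)-4-[(7-methoxy-2,2-diphenyl-1,3-benzodioxol-5-yl)methyl]dihydrofuran-2(3H)-one, via ketene silyl acetal 9 (not isolated)
Conditions: LDA, THF, −78 °C, then TMSCl; solvent change; 8, BF3·OEt2, CH2Cl2, −78 °C
Reagents that add atoms: chlorotrimethylsilane, C[Si](C)(C)Cl (its atoms stay in 9 only)
Why: Mukaiyama-type alkylation of ketene silyl acetal 9 with the dimethoxycarbenium ion from the orthoformate brings in C1 at the aldehyde level, and the electrophile comes anti to the C3 arylmethyl group, which sets C2 trans to C3, the arrangement also favoured at equilibrium.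

Step 6
Reactants: 10 (3S,4R)-3-(dimethoxymethyl)-4-[(7-methoxy-2,2-diphenyl-1,3-benzodioxol-5-yl)methyl]dihydrofuran-2(3H)-one
Product: 12 [(3R,4R)-2-methoxy-4-[(7-methoxy-2,2-diphenyl-1,3-benzodioxol-5-yl)methyl]tetrahydrofuran-3-yl]methanol (3,4-cis, anomer mixture), via diol acetal 11 (not isolated)
Conditions: LiAlH4, THF, 0 °C, aq. NaOH work-up; then CSA (5 mol %), CH2Cl2, rt
Reagents that add atoms: none
Why: Hydride reduction of the lactone followed by acid-catalysed transacetalisation, in which only the C9′ hydroxyl can close a five-membered ring on C1 (the C9 hydroxyl could only form an oxetane), moves the oxygen ring from C9 to C1 without exposing a free aldehyde or touching C2 and C3, so the trans lactone becomes the 3,4-cis tetrahydrofuran.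

Step 7
Reactants: 13 [4-(benzyloxy)-3-methoxyphenyl]boronic acid
Product: 14 potassium [4-(benzyloxy)-3-methoxyphenyl]trifluoroborate
Conditions: KHF2 (aq., 3 equiv), MeOH, rt
Reagents that add atoms: potassium hydrogen difluoride, [K+].F.[F-]
Why: Conversion of a boronic acid to its potassium trifluoroborate gives a crystalline, monomeric aryl donor that releases its reactivity only when BF3 is added.

Step 8
Reactants: 12 [(3R,4R)-2-methoxy-4-[(7-methoxy-2,2-diphenyl-1,3-benzodioxol-5-yl)methyl]tetrahydrofuran-3-yl]methanol; 14 potassium [4-(benzyloxy)-3-methoxyphenyl]trifluoroborate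
Product: 17 (1S,2R,3R)-1-[4-(benzyloxy)-3-methoxyphenyl]-2,3-bis(hydroxymethyl)-6-methoxy-7,8-(diphenylmethylenedioxy)-1,2,3,4-tetrahydronaphthalene, via aryldifluoroborane 15 (not isolated), via 2-aryltetrahydrofuran 16 (not isolated)
Conditions: 14 (1.2 equiv), BF3·OEt2 (4 equiv), CH2Cl2/MeCN, −40 °C → rt
Reagents that add atoms: none
Why: BF3·OEt2 takes a fluoride from 14 and the Lewis-acidic aryldifluoroborane 15 ionises the exocyclic methoxy group of acetal 12, so that the cyclic oxocarbenium ion (C1=O9′+) is born next to its own aryl donor and takes up the aryl group by ipso transfer from boron, which makes the C1–C1′ bond and gives 16 (closest known reaction type: BF3-promoted coupling of potassium aryltrifluoroborates with acetals). On warming, BF3 reopens the benzylic C1–O9′ bond of 16, because C1′ stands para to the benzyloxy oxygen, and the planar p-alkoxybenzyl cation is caught by C8a of ring A in an intramolecular Friedel–Crafts alkylation (closest known reaction type: the acid-induced rearrangement of 7,9′-epoxylignans of the lariciresinol type to aryltetralins). Ring B closes 6-exo-trig with respect to the quinone-methide-like C1=C1′ bond, with the arene bond C4a–C8a inside the new ring, while the tetrahydrofuran ring is opened and the C9′ hydroxyl is set free. C1 is the only new stereocentre and is set in this closure, whatever its configuration in 16, by C2 and C3 through a chair-like transition state with the aryl group and both CH2O groups pseudo-equatorial, which should give the 1,2-trans-2,3-trans array (1S,2R,3R). The site on the pendant ring is fixed by boron, and on ring A the closure should go to C8a (para to the C6 methoxy group, beside the ketal oxygen O8 that the five-membered ring ties back) and not to C5, which is screened by the methoxy methyl group that O7 forces to that side. The order of events is secured because ring A could reach the cyclic oxocarbenium ion only from the face that carries the cis CH2OH group on C2 and only by building a strained 6-oxabicyclo[3.2.1]octane, and a second intermolecular arylation of the cation is outrun by the unstrained six-ring closure when 14 is kept near one equivalent.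

Step 9
Reactants: 17 (1S,2R,3R)-1-[4-(benzyloxy)-3-methoxyphenyl]-2,3-bis(hydroxymethyl)-6-methoxy-7,8-(diphenylmethylenedioxy)-1,2,3,4-tetrahydronaphthalene
Product: 18 (1S,2R,3R)-1-(4-hydroxy-3-methoxyphenyl)-2,3-bis(hydroxymethyl)-6-methoxy-1,2,3,4-tetrahydronaphthalene-7,8-diol (target)
Conditions: H2 (1–4 bar), Pd(OH)2/C, MeOH/EtOAc, rt, air excluded on work-up
Reagents that add atoms: none
Why: Catalytic hydrogenolysis cleaves the O-benzyl bond and both benzhydrylic C–O bonds of the ketal in one operation, while C1, C2 and C3 carry no benzylic C–O bond and are not affected.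

**Compound list**

1 | 3,4-dihydroxy-5-methoxybenzaldehyde | COc1cc(C=O)cc(O)c1O | starting material
2 | 7-methoxy-2,2-diphenyl-1,3-benzodioxole-5-carbaldehyde | COc1cc(C=O)cc2OC(c3ccccc3)(c3ccccc3)Oc12 | intermediate
3 | dimethyl succinate | COC(=O)CCC(=O)OC | starting material
4 | (E)-3-(methoxycarbonyl)-4-(7-methoxy-2,2-diphenyl-1,3-benzodioxol-5-yl)but-3-enoic acid | COC(=O)/C(CC(=O)O)=C/c1cc(OC)c2OC(c3ccccc3)(c3ccccc3)Oc2c1 | intermediate
5 | (3R)-3-(methoxycarbonyl)-4-(7-methoxy-2,2-diphenyl-1,3-benzodioxol-5-yl)butanoic acid | COC(=O)[C@H](Cc1cc(OC)c2OC(c3ccccc3)(c3ccccc3)Oc2c1)CC(=O)O | intermediate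
6 | (3R)-3-(hydroxymethyl)-4-(7-methoxy-2,2-diphenyl-1,3-benzodioxol-5-yl)butanoic acid | OC[C@H](Cc1cc(OC)c2OC(c3ccccc3)(c3ccccc3)Oc2c1)CC(=O)O | intermediate
7 | (4R)-4-[(7-methoxy-2,2-diphenyl-1,3-benzodioxol-5-yl)methyl]dihydrofuran-2(3H)-one | O=C1OC[C@H](Cc2cc(OC)c3OC(c4ccccc4)(c4ccccc4)Oc3c2)C1 | intermediate
8 | trimethyl orthoformate | COC(OC)OC | starting material
9 | (3R)-3-[(7-methoxy-2,2-diphenyl-1,3-benzodioxol-5-yl)methyl]-5-(trimethylsilyloxy)-2,3-dihydrofuran | C[Si](C)(C)OC1=C[C@@H](Cc2cc(OC)c3OC(c4ccccc4)(c4ccccc4)Oc3c2)CO1 | intermediate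
10 | (3S,4R)-3-(dimethoxymethyl)-4-[(7-methoxy-2,2-diphenyl-1,3-benzodioxol-5-yl)methyl]dihydrofuran-2(3H)-one (trans) | O=C1OC[C@H](Cc2cc(OC)c3OC(c4ccccc4)(c4ccccc4)Oc3c2)[C@H]1C(OC)OC | intermediate
11 | (2R,3R)-2-(dimethoxymethyl)-3-[(7-methoxy-2,2-diphenyl-1,3-benzodioxol-5-yl)methyl]butane-1,4-diol | COC(OC)[C@@H](CO)[C@H](CO)Cc1cc(OC)c2OC(c3ccccc3)(c3ccccc3)Oc2c1 | intermediate
12 | [(3R,4R)-2-methoxy-4-[(7-methoxy-2,2-diphenyl-1,3-benzodioxol-5-yl)methyl]tetrahydrofuran-3-yl]methanol (3,4-cis, anomers) | COC1OC[C@H](Cc2cc(OC)c3OC(c4ccccc4)(c4ccccc4)Oc3c2)[C@@H]1CO | intermediate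
13 | [4-(benzyloxy)-3-methoxyphenyl]boronic acid | COc1cc(B(O)O)ccc1OCc1ccccc1 | starting material
14 | potassium [4-(benzyloxy)-3-methoxyphenyl]trifluoroborate | COc1cc([B-](F)(F)F)ccc1OCc1ccccc1.[K+] | intermediate
15 | [4-(benzyloxy)-3-methoxyphenyl]difluoroborane | COc1cc(B(F)F)ccc1OCc1ccccc1 | intermediate
16 | [(3R,4R)-2-[4-(benzyloxy)-3-methoxyphenyl]-4-[(7-methoxy-2,2-diphenyl-1,3-benzodioxol-5-yl)methyl]tetrahydrofuran-3-yl]methanol (either configuration at C1) | COc1cc(C2OC[C@H](Cc3cc(OC)c4OC(c5ccccc5)(c5ccccc5)Oc4c3)[C@@H]2CO)ccc1OCc1ccccc1 | intermediate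
17 | (1S,2R,3R)-1-[4-(benzyloxy)-3-methoxyphenyl]-2,3-bis(hydroxymethyl)-6-methoxy-7,8-(diphenylmethylenedioxy)-1,2,3,4-tetrahydronaphthalene | COc1cc([C@H]2c3c(cc(OC)c4OC(c5ccccc5)(c5ccccc5)Oc34)C[C@@H](CO)[C@@H]2CO)ccc1OCc1ccccc1 | intermediate
18 | (1S,2R,3R)-1-(4-hydroxy-3-methoxyphenyl)-2,3-bis(hydroxymethyl)-6-methoxy-1,2,3,4-tetrahydronaphthalene-7,8-diol | COc1cc([C@H]2c3c(cc(OC)c(O)c3O)C[C@@H](CO)[C@@H]2CO)ccc1O | target

Total step count: 9. Longest linear sequence: 8 (steps 1–6, 8, 9).

**Steps most likely to fail**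

**Step 8.**
- What may go wrong:
  - Ring A may attack the activated acetal carbon before the aryl group arrives, after endocyclic C–O cleavage.
  - The closure may drift to C5.
  - The boron reagent may be lost by protodeboronation.
  - BF3 may open the diaryl ketal.
- Fallback (from 12, back at 17): the two C–C bonds are made in separate flasks, the first under basic conditions where ring A is inert. Mild aqueous acid (AcOH/H2O/THF) turns 12 into the lactol (3R,4R)-3-(hydroxymethyl)-4-[(7-methoxy-2,2-diphenyl-1,3-benzodioxol-5-yl)methyl]tetrahydrofuran-2-ol F1. The Grignard reagent [4-(benzyloxy)-3-methoxyphenyl]magnesium bromide F2 is made from commercial 1-(benzyloxy)-4-bromo-2-methoxybenzene and magnesium. It adds in excess to the open hydroxy aldehyde form of F1 and gives the triol (2R,3R)-1-[4-(benzyloxy)-3-methoxyphenyl]-2-(hydroxymethyl)-3-[(7-methoxy-2,2-diphenyl-1,3-benzodioxol-5-yl)methyl]butane-1,4-diol F3. A catalytic amount of camphorsulfonic acid (or dilute TFA) in CH2Cl2 then ionises only the p-alkoxybenzylic alcohol of F3 and closes ring B to 17.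

**Step 5.**
- What may go wrong:
  - O-silylation may be incomplete, or the ketene silyl acetal may hydrolyse during the solvent change.
  - The uptake of the carbenium ion may be slow.
  - The Lewis acid may attack the ketal.
- Fallback (from 7, back at 10): C1 is brought in by a Claisen condensation instead of a cationic alkylation. Ethyl formate and NaH convert 7 into the enolised formyl lactone (4R)-3-(hydroxymethylidene)-4-[(7-methoxy-2,2-diphenyl-1,3-benzodioxol-5-yl)methyl]dihydrofuran-2(3H)-one F4. Methanol with trimethyl orthoformate and catalytic TsOH converts F4 into the dimethyl acetal 10. C2 settles trans to C3 by acid-mediated equilibration.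

**Step 9.**
- What may go wrong:
  - Hydrogenolysis of the hindered diaryl ketal beside C1 may be slow or incomplete.
  - The catalyst may be poisoned.
  - The freed catechol may oxidise in air.
- Fallback (from 17, back at 18): the ketal is removed by hydrolysis instead of reduction. TFA/H2O in CH2Cl2 gives the catechol (1S,2R,3R)-1-[4-(benzyloxy)-3-methoxyphenyl]-2,3-bis(hydroxymethyl)-6-methoxy-1,2,3,4-tetrahydronaphthalene-7,8-diol F5. A short hydrogenolysis over Pd/C then has to cleave only the one unhindered benzyl ether of F5 to reach 18.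

**Further compounds**

F1 | step 8 | (3R,4R)-3-(hydroxymethyl)-4-[(7-methoxy-2,2-diphenyl-1,3-benzodioxol-5-yl)methyl]tetrahydrofuran-2-ol | OC1OC[C@H](Cc2cc(OC)c3OC(c4ccccc4)(c4ccccc4)Oc3c2)[C@@H]1CO
F2 | step 8 | [4-(benzyloxy)-3-methoxyphenyl]magnesium bromide | COc1cc([Mg]Br)ccc1OCc1ccccc1
F3 | step 8 | (2R,3R)-1-[4-(benzyloxy)-3-methoxyphenyl]-2-(hydroxymethyl)-3-[(7-methoxy-2,2-diphenyl-1,3-benzodioxol-5-yl)methyl]butane-1,4-diol | COc1cc(C(O)[C@@H](CO)[C@H](CO)Cc2cc(OC)c3OC(c4ccccc4)(c4ccccc4)Oc3c2)ccc1OCc1ccccc1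
F4 | step 5 | (4R)-3-(hydroxymethylidene)-4-[(7-methoxy-2,2-diphenyl-1,3-benzodioxol-5-yl)methyl]dihydrofuran-2(3H)-one | O=C1OC[C@H](Cc2cc(OC)c3OC(c4ccccc4)(c4ccccc4)Oc3c2)C1=CO
F5 | step 9 | (1S,2R,3R)-1-[4-(benzyloxy)-3-methoxyphenyl]-2,3-bis(hydroxymethyl)-6-methoxy-1,2,3,4-tetrahydronaphthalene-7,8-diol | COc1cc([C@H]2c3c(cc(OC)c(O)c3O)C[C@@H](CO)[C@@H]2CO)ccc1OCc1ccccc1
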